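Ring D, the meta-phenylene, is made last and from acyclic carbons. It carries only the ether oxygen to ring A (the hydroquinone-derived ring) and the CH2 of the ethano bridge to ring C (the para-phenylene), in a 1,3 relation. A buta-1,3-dien-2-yl ether on the ring A oxygen and an alkynal ending the ring C side chain match this pattern: one Diels–Alder reaction forms both new ring D C–C bonds and closes the six-membered and the 18-membered ring together. The precursor is the open A–B–C triaryl chain with the dienyl ether at one end and CH2CH2C≡C–CHO at the other; the formyl group steers regiochemistry and later leaves as CO.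

Key step: step 12

Remarks on the chemistry
- Ring labels: ring A carries the oxygen para to the ether oxygen that leads to ring D; ring B carries the oxygen ortho to the ether oxygen that leads to ring C; ring C is the para-phenylene; ring D is the meta-phenylene.
- Assumption: methyl 3-(4-hydroxyphenyl)propanoate (5) is bought as such; it is one Fischer esterification away from phloretic acid.
- Precursor design: the alkyne is kept latent as a 1,1-dibromoalkene until after the titanium methylenation, so that no alkyne meets the titanium carbene. Dienyl ether 14 and precursor 16 are not stored; 16 goes straight into dilute hot toluene.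
- No compound of the main route has a stereocentre. The only stereo-element is the stilbene double bond of 8 (E/Z mixture), which step 6 removes.

Step 1
Reactants: 1 2-hydroxy-5-methoxybenzaldehyde
Product: 2 2-(benzyloxy)-5-methoxybenzaldehyde
Conditions: BnBr, K2CO3, DMF, rt
Reagents that add atoms: benzyl bromide, BrCc1ccccc1
Why: Williamson etherification of the phenoxide with a benzylic bromide should be clean, and the benzyl ether masks the ring A phenol through the Wittig step and is removed at no extra cost in step 6.

Step 2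
Reactants: 2 2-(benzyloxy)-5-methoxybenzaldehyde
Product: 3 [2-(benzyloxy)-5-methoxyphenyl]methanol
Conditions: NaBH4, MeOH, 0 °C
Reagents that add atoms: none
Why: Borohydride reduction of an aryl aldehyde to the benzylic alcohol is fast and leaves both ethers untouched.

Step 3
Reactants: 3 [2-(benzyloxy)-5-methoxyphenyl]methanol
Product: 4 {[2-(benzyloxy)-5-methoxyphenyl]methyl}triphenylphosphonium bromide
Conditions: PPh3·HBr, MeCN, reflux
Reagents that add atoms: triphenylphosphine hydrobromide, [Br-].[PH+](c1ccccc1)(c1ccccc1)c1ccccc1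
Why: The electron-rich benzylic alcohol ionises under HBr and is captured by triphenylphosphine (direct alcohol-to-phosphonium salt formation, SN1-like), giving the crystalline Wittig salt without a separate bromide.

Step 4
Reactants: 5 methyl 3-(4-hydroxyphenyl)propanoate; 6 (5-formyl-2-methoxyphenyl)boronic acid
Product: 7 methyl 3-[4-(5-formyl-2-methoxyphenoxy)phenyl]propanoate
Conditions: Cu(OAc)2 (0.3 equiv), pyridine, 4 Å MS, CH2Cl2, O2 (1 atm), rt
Reagents that add atoms: none
Why: Chan–Lam oxidative coupling of a phenol with an arylboronic acid, turned over by O2, forms the B–O–C diaryl ether at room temperature and tolerates both the aldehyde and the ester.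

Step 5
Reactants: 7 methyl 3-[4-(5-formyl-2-methoxyphenoxy)phenyl]propanoate; 4 {[2-(benzyloxy)-5-methoxyphenyl]methyl}triphenylphosphonium bromide
Product: 8 methyl 3-[4-(5-{2-[2-(benzyloxy)-5-methoxyphenyl]ethenyl}-2-methoxyphenoxy)phenyl]propanoate (E/Z mixture)
Conditions: K2CO3, 18-crown-6 (cat.), CH2Cl2, reflux
Reagents that add atoms: none
Why: Wittig olefination of the aryl aldehyde by the semi-stabilised benzylic ylide, under mild solid–liquid conditions that spare the methyl ester, should give the stilbene as an E/Z mixture whose geometry does not matter because the double bond is saturated next.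

Step 6
Reactants: 8 methyl 3-[4-(5-{2-[2-(benzyloxy)-5-methoxyphenyl]ethenyl}-2-methoxyphenoxy)phenyl]propanoate
Product: 9 methyl 3-[4-(5-{2-(2-hydroxy-5-methoxyphenyl)ethyl}-2-methoxyphenoxy)phenyl]propanoate
Conditions: H2 (1 atm), 10% Pd/C, EtOAc–MeOH, rt
Reagents that add atoms: none
Why: Catalytic hydrogenation over palladium saturates the stilbene and hydrogenolyses the benzyl ether in the same operation, leaving the ester, the diaryl ether and the methyl ethers intact.

Step 7
Reactants: 9 methyl 3-[4-(5-{2-(2-hydroxy-5-methoxyphenyl)ethyl}-2-methoxyphenoxy)phenyl]propanoate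
Product: 10 3-[4-(5-{2-(2-hydroxy-5-methoxyphenyl)ethyl}-2-methoxyphenoxy)phenyl]propanal
Conditions: i-Bu2AlH (2.3 equiv), CH2Cl2, −78 °C; MeOH, then aq. potassium sodium tartrate (KNaC4H4O6)
Reagents that add atoms: none
Why: Partial reduction of a methyl ester with diisobutylaluminium hydride at −78 °C with a cold quench is arrested at the aldehyde, one extra equivalent of hydride being spent on the phenol O–H.

Step 8
Reactants: 10 3-[4-(5-{2-(2-hydroxy-5-methoxyphenyl)ethyl}-2-methoxyphenoxy)phenyl]propanal
Product: 11 2-[2-(3-{4-(4,4-dibromobut-3-en-1-yl)phenoxy}-4-methoxyphenyl)ethyl]-4-methoxyphenol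
Conditions: CBr4, PPh3, Zn dust, CH2Cl2, rt (reagent preformed); then 10, rt
Reagents that add atoms: carbon tetrabromide, BrC(Br)(Br)Br
Why: Ramirez dibromo-olefination (first half of the Corey–Fuchs sequence) with the zinc-derived ylide converts the aldehyde into the 1,1-dibromoalkene under neutral conditions that tolerate the free phenol, and this group is a latent alkyne that stays inert in step 10.

Step 9
Reactants: 11 2-[2-(3-{4-(4,4-dibromobut-3-en-1-yl)phenoxy}-4-methoxyphenyl)ethyl]-4-methoxyphenol; 12 acryloyl chloride
Product: 13 2-[2-(3-{4-(4,4-dibromobut-3-en-1-yl)phenoxy}-4-methoxyphenyl)ethyl]-4-methoxyphenyl prop-2-enoate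
Conditions: Et3N, CH2Cl2, 0 °C
Reagents that add atoms: none
Why: O-acylation of the phenol by the acid chloride in the presence of a tertiary amine should give the aryl acrylate at 0 °C without touching the dibromoalkene.

Step 10
Reactants: 13 2-[2-(3-{4-(4,4-dibromobut-3-en-1-yl)phenoxy}-4-methoxyphenyl)ethyl]-4-methoxyphenyl prop-2-enoate
Product: 14 1-(buta-1,3-dien-2-yloxy)-2-[2-(3-{4-(4,4-dibromobut-3-en-1-yl)phenoxy}-4-methoxyphenyl)ethyl]-4-methoxybenzene
Conditions: Cp2Ti(μ-Cl)(μ-CH2)AlMe2 (1.3 equiv), pyridine (cat.), THF–PhMe, −40 → 0 °C; dilute aq. NaOH; filtration through basic Al2O3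
Reagents that add atoms: Tebbe reagent Cp2Ti(μ-Cl)(μ-CH2)AlMe2, C[Al-]1(C)C[Ti]([Cl+]1)(C1C=CC=C1)C1C=CC=C1
Why: Tebbe methylenation, established for aryl esters and for conjugated esters, exchanges the ester C=O for C=CH2 by [2+2] addition of the titanium methylidene and cycloreversion, so the acrylate becomes the 2-aryloxybuta-1,3-diene under non-acidic conditions while the dibromoalkene and the arenes are spectators.

Step 11
Reactants: 14 1-(buta-1,3-dien-2-yloxy)-2-[2-(3-{4-(4,4-dibromobut-3-en-1-yl)phenoxy}-4-methoxyphenyl)ethyl]-4-methoxybenzene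
Product: 16 5-{4-[5-(2-{2-(buta-1,3-dien-2-yloxy)-5-methoxyphenyl}ethyl)-2-methoxyphenoxy]phenyl}pent-2-ynal, via lithium acetylide 15 (not isolated)
Conditions: n-BuLi (2.1 equiv), THF, −78 °C; DMF, −78 → −20 °C; inverse quench into cold aq. KH2PO4/MTBE
Reagents that add atoms: n-butyllithium, [Li]CCCC (lithium of 15); N,N-dimethylformamide, CN(C)C=O (formyl group of 16)
Why: Corey–Fuchs alkyne formation (bromine–lithium exchange, elimination and deprotonation by two equivalents of n-BuLi at −78 °C, far faster than any attack on the dienyl ether) gives the lithium acetylide, and its formylation with DMF followed by an inverse buffered quench releases the alkynal without exposing the dienyl ether to strong acid or the alkynal to free dimethylamine.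

Step 12
Reactants: 16 5-{4-[5-(2-{2-(buta-1,3-dien-2-yloxy)-5-methoxyphenyl}ethyl)-2-methoxyphenoxy]phenyl}pent-2-ynal
Product: 17 macrocyclic cyclohexa-1,4-diene-1-carbaldehyde (18-membered ring; ring D is a cyclohexa-1,4-diene with CHO on C1, the CH2CH2 link to ring C on C2, the oxygen to ring A on C4, and CH2 at C3 and C6; rings A and B as methyl ethers)
Conditions: PhMe, 110 °C, syringe-pump addition to a final 1 mM, BHT (cat.), N2
Reagents that add atoms: none
Why: On heating, the s-cis 2-aryloxybutadiene and the tethered alkynal should combine in a concerted, asynchronous thermal [4+2] cycloaddition of normal electron demand, in which the ring A oxygen on diene C2 raises the HOMO and puts its largest coefficient on the neighbouring CH2 terminus, while the formyl group lowers the alkyne LUMO and puts its largest coefficient on the carbon that bears the CH2CH2 chain. The closest known reaction type is the Diels–Alder addition of 2-alkoxy- and 2-silyloxybutadienes to acetylenic aldehydes and esters, run here as a macrocyclising type 2 intramolecular variant in which the tether leaves from diene C2. The six-membered ring D closes by cycloaddition through both new C–C bonds, and the 18-membered ring closes through the bond between the diene CH2 next to the aryloxy carbon and the chain-bearing alkyne carbon, so that the macrocycle bridges ring D 1,3. No stereocentre is formed, because both new sp3 carbons are CH2 groups of a cyclohexa-1,4-diene. The step needs regioselectivity (formyl 1,4 and side chain 1,3 to the ether oxygen, not the 1,4-bridged 19-membered alternative), which the matched donor on diene C2 and acceptor on the alkyne secure, and it needs ring closure to outrun oligomerisation, which slow addition to high dilution should secure.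

Step 13
Reactants: 17 macrocyclic cyclohexa-1,4-diene-1-carbaldehyde
Product: 18 macrocyclic aryl aldehyde (ring D aromatic: CHO ortho to the CH2CH2 link to ring C and para to the oxygen to ring A; rings A and B as methyl ethers)
Conditions: DDQ (1.1 equiv), CH2Cl2, 0 °C → rt
Reagents that add atoms: none
Why: Dehydrogenation of the cyclohexa-1,4-diene by DDQ (hydride abstraction from a doubly allylic CH2, then proton loss) is driven by aromatisation and is much faster than oxidation of the benzylic ethano bridges.

Step 14
Reactants: 18 macrocyclic aryl aldehyde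
Product: 19 di-O-methyl dihydroptychantol A (the target with OMe on rings A and B)
Conditions: [RhCl(cod)]2 (5 mol%), dppp (12 mol%), diglyme, 162 °C, N2 sweep
Reagents that add atoms: none
Why: Tsuji–Wilkinson-type decarbonylation, in its catalytic form with a rhodium–dppp complex, proceeds by oxidative addition of the formyl C–H bond, CO extrusion and C–H reductive elimination, and is well established for ortho-substituted aryl aldehydes.

Step 15
Reactants: 19 di-O-methyl dihydroptychantol A
Product: 20 dihydroptychantol A
Conditions: BBr3 (6 equiv), CH2Cl2, −78 °C → rt; ice-water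
Reagents that add atoms: none
Why: Lewis-acid cleavage of aryl methyl ethers by BBr3 (bromide attack on the methyl group of the boron-complexed ether) should free both phenols while the diaryl ethers and the ethano bridges are inert.

Compound list
1 | 2-hydroxy-5-methoxybenzaldehyde | COc1ccc(O)c(C=O)c1 | starting material
2 | 2-(benzyloxy)-5-methoxybenzaldehyde | COc1ccc(OCc2ccccc2)c(C=O)c1 | intermediate
3 | [2-(benzyloxy)-5-methoxyphenyl]methanol | COc1ccc(OCc2ccccc2)c(CO)c1 | intermediate
4 | {[2-(benzyloxy)-5-methoxyphenyl]methyl}triphenylphosphonium bromide | COc1ccc(OCc2ccccc2)c(C[P+](c2ccccc2)(c2ccccc2)c2ccccc2)c1.[Br-] | intermediate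
5 | methyl 3-(4-hydroxyphenyl)propanoate | COC(=O)CCc1ccc(O)cc1 | starting material
6 | (5-formyl-2-methoxyphenyl)boronic acid | COc1ccc(C=O)cc1B(O)O | starting material
7 | methyl 3-[4-(5-formyl-2-methoxyphenoxy)phenyl]propanoate | COC(=O)CCc1ccc(cc1)Oc1cc(C=O)ccc1OC | intermediate
8 | methyl 3-[4-(5-{2-[2-(benzyloxy)-5-methoxyphenyl]ethenyl}-2-methoxyphenoxy)phenyl]propanoate, E/Z mixture | COC(=O)CCc1ccc(cc1)Oc1cc(C=Cc2cc(OC)ccc2OCc2ccccc2)ccc1OC | intermediate
9 | methyl 3-[4-(5-{2-(2-hydroxy-5-methoxyphenyl)ethyl}-2-methoxyphenoxy)phenyl]propanoate | COC(=O)CCc1ccc(cc1)Oc1cc(CCc2cc(OC)ccc2O)ccc1OC | intermediate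
10 | 3-[4-(5-{2-(2-hydroxy-5-methoxyphenyl)ethyl}-2-methoxyphenoxy)phenyl]propanal | O=CCCc1ccc(cc1)Oc1cc(CCc2cc(OC)ccc2O)ccc1OC | intermediate
11 | 2-[2-(3-{4-(4,4-dibromobut-3-en-1-yl)phenoxy}-4-methoxyphenyl)ethyl]-4-methoxyphenol | BrC(Br)=CCCc1ccc(cc1)Oc1cc(CCc2cc(OC)ccc2O)ccc1OC | intermediate
12 | acryloyl chloride | C=CC(Cl)=O | starting material
13 | 2-[2-(3-{4-(4,4-dibromobut-3-en-1-yl)phenoxy}-4-methoxyphenyl)ethyl]-4-methoxyphenyl prop-2-enoate | C=CC(=O)Oc1ccc(OC)cc1CCc1ccc(OC)c(c1)Oc1ccc(cc1)CCC=C(Br)Br | intermediate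
14 | 1-(buta-1,3-dien-2-yloxy)-2-[2-(3-{4-(4,4-dibromobut-3-en-1-yl)phenoxy}-4-methoxyphenyl)ethyl]-4-methoxybenzene | C=CC(=C)Oc1ccc(OC)cc1CCc1ccc(OC)c(c1)Oc1ccc(cc1)CCC=C(Br)Br | intermediate
15 | lithium acetylide of the dienyl ether: (4-{4-[5-(2-{2-(buta-1,3-dien-2-yloxy)-5-methoxyphenyl}ethyl)-2-methoxyphenoxy]phenyl}but-1-yn-1-yl)lithium | C=CC(=C)Oc1ccc(OC)cc1CCc1ccc(OC)c(c1)Oc1ccc(cc1)CCC#C[Li] | intermediate (not isolated)
16 | 5-{4-[5-(2-{2-(buta-1,3-dien-2-yloxy)-5-methoxyphenyl}ethyl)-2-methoxyphenoxy]phenyl}pent-2-ynal, the key-step precursor | C=CC(=C)Oc1ccc(OC)cc1CCc1ccc(OC)c(c1)Oc1ccc(cc1)CCC#CC=O | intermediate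
17 | macrocyclic cyclohexa-1,4-diene-1-carbaldehyde, the key-step product | COc1ccc2c(c1)CCc1ccc(OC)c(c1)Oc1ccc(cc1)CCC1=C(C=O)CC=C(C1)O2 | intermediate
18 | macrocyclic aryl aldehyde (ring D aromatic, CHO para to the ether oxygen) | COc1ccc2c(c1)CCc1ccc(OC)c(c1)Oc1ccc(cc1)CCc1cc(ccc1C=O)O2 | intermediate
19 | di-O-methyl dihydroptychantol A | COc1ccc2c(c1)CCc1ccc(OC)c(c1)Oc1ccc(cc1)CCc1cccc(c1)O2 | intermediate
20 | dihydroptychantol A | Oc1ccc2c(c1)CCc1ccc(O)c(c1)Oc1ccc(cc1)CCc1cccc(c1)O2 | target

Total step count: 15.
Longest linear sequence: 14 steps (from 1 through steps 1–3 and 5–15 to 20).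

Steps most likely to fail

Step 12. What may go wrong: intermolecular cycloaddition and oligomerisation outrun ring closure, or the dienyl ether is lost thermally before it cyclises. Fallback: the 18-membered ring is closed at the ring A–O–ring D ether by intramolecular SNAr on a preformed, nitrile-activated ring D, a closure with a long record for macrocyclic diaryl ethers. It sets out from 6 and 4. Chan–Lam coupling of 6 with 4-vinylphenol (Cu(OAc)2, pyridine, O2, CH2Cl2) should give 4-methoxy-3-(4-vinylphenoxy)benzaldehyde F1. Wittig reaction of F1 with 4 (K2CO3, 18-crown-6, CH2Cl2) should give the vinyl stilbene F2. Heck coupling of the terminal vinyl group with 2-bromo-4-fluorobenzonitrile (Pd(OAc)2, P(o-tol)3, Et3N, DMF, 100 °C) should give the distyryl fluoro nitrile F3. Hydrogenation (H2, Pd/C, EtOAc) saturates both C=C bonds and removes the benzyl group to give the phenol fluoro nitrile F4. Cs2CO3 in DMF at about 2 mM and 100 °C displaces the fluoride para to the nitrile and gives the macrocyclic nitrile F5. i-Bu2AlH followed by aqueous acid turns the nitrile into the aldehyde, which is 18, and the route is rejoined before step 14.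

Step 10. What may go wrong: the titanium methylidene is diverted by the acrylate C=C bond or by loss of aryloxide, or the dienyl ether hydrolyses during isolation. Fallback: the dienyl ether is made by elimination, without titanium. It sets out from 10. Ohira–Bestmann homologation (dimethyl (1-diazo-2-oxopropyl)phosphonate, K2CO3, MeOH) should give the terminal alkyne phenol F6. Palladium-catalysed opening of butadiene monoxide by the phenol at the allylic carbon (Pd2(dba)3, racemic DACH-phenyl Trost ligand, CH2Cl2) should give the racemic 2-aryloxybut-3-en-1-ol F7. MsCl and Et3N give the mesylate F8. KOt-Bu in THF at 0 °C removes methanesulfonate by E2 across the allylic, oxygen-bearing C–H and gives the dienyl ether alkyne F9. LiN(i-Pr)2 at −78 °C, then DMF and the same buffered quench, give 16 through 15, and the route is rejoined at the key step.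

Step 14. What may go wrong: CO extrusion from the ortho-substituted aryl aldehyde is slow or incomplete at the temperature the rhodium catalyst needs. Fallback: the formyl carbon is excised oxidatively and the resulting C–O bond is reduced. It sets out from 18. Baeyer–Villiger (Dakin-type) oxidation with mCPBA in CH2Cl2, in which the aryl group migrates because the ring A oxygen sits para, should give the aryl formate F10. K2CO3 in MeOH gives the phenol F11, and Tf2O with pyridine the aryl triflate F12. Pd(OAc)2, dppf, HCO2H and Et3N in DMF at 80 °C reduce the triflate to the arene, which is 19, and the route is rejoined before step 15.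

Further compounds
F1 | step 12 | 4-methoxy-3-(4-vinylphenoxy)benzaldehyde | COc1ccc(C=O)cc1Oc1ccc(C=C)cc1
F2 | step 12 | 1-(benzyloxy)-4-methoxy-2-{2-[4-methoxy-3-(4-vinylphenoxy)phenyl]ethenyl}benzene, E/Z mixture | C=Cc1ccc(cc1)Oc1cc(C=Cc2cc(OC)ccc2OCc2ccccc2)ccc1OC
F3 | step 12 | 2-{2-[4-(5-{2-[2-(benzyloxy)-5-methoxyphenyl]ethenyl}-2-methoxyphenoxy)phenyl]ethenyl}-4-fluorobenzonitrile (new C=C expected E, older C=C E/Z) | N#Cc1ccc(F)cc1C=Cc1ccc(cc1)Oc1cc(C=Cc2cc(OC)ccc2OCc2ccccc2)ccc1OC
F4 | step 12 | 4-fluoro-2-{2-[4-(5-{2-(2-hydroxy-5-methoxyphenyl)ethyl}-2-methoxyphenoxy)phenyl]ethyl}benzonitrile | N#Cc1ccc(F)cc1CCc1ccc(cc1)Oc1cc(CCc2cc(OC)ccc2O)ccc1OC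
F5 | step 12 | macrocyclic nitrile (18 with C≡N in place of CHO) | COc1ccc2c(c1)CCc1ccc(OC)c(c1)Oc1ccc(cc1)CCc1cc(ccc1C#N)O2
F6 | step 10 | 2-[2-(3-{4-(but-3-yn-1-yl)phenoxy}-4-methoxyphenyl)ethyl]-4-methoxyphenol | C#CCCc1ccc(cc1)Oc1cc(CCc2cc(OC)ccc2O)ccc1OC
F7 | step 10 | racemic 2-{2-[2-(3-{4-(but-3-yn-1-yl)phenoxy}-4-methoxyphenyl)ethyl]-4-methoxyphenoxy}but-3-en-1-ol | C=CC(CO)Oc1ccc(OC)cc1CCc1ccc(OC)c(c1)Oc1ccc(cc1)CCC#C
F8 | step 10 | racemic methanesulfonate of F7 | C=CC(COS(C)(=O)=O)Oc1ccc(OC)cc1CCc1ccc(OC)c(c1)Oc1ccc(cc1)CCC#C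
F9 | step 10 | 1-(buta-1,3-dien-2-yloxy)-2-[2-(3-{4-(but-3-yn-1-yl)phenoxy}-4-methoxyphenyl)ethyl]-4-methoxybenzene | C=CC(=C)Oc1ccc(OC)cc1CCc1ccc(OC)c(c1)Oc1ccc(cc1)CCC#C
F10 | step 14 | macrocyclic aryl formate (18 with O–CHO in place of CHO) | COc1ccc2c(c1)CCc1ccc(OC)c(c1)Oc1ccc(cc1)CCc1cc(ccc1OC=O)O2
F11 | step 14 | macrocyclic ring D phenol (18 with OH in place of CHO) | COc1ccc2c(c1)CCc1ccc(OC)c(c1)Oc1ccc(cc1)CCc1cc(ccc1O)O2
F12 | step 14 | macrocyclic ring D aryl triflate | COc1ccc2c(c1)CCc1ccc(OC)c(c1)Oc1ccc(cc1)CCc1cc(ccc1OS(=O)(=O)C(F)(F)F)O2
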